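**Plan**

1. Ring numbering: C1 (C=O), C2 (C–benzoyl), C3 (C–OH), C4 (C(prenyl)2), C5 (C–OH), C6 (C–prenyl). The first cut removes one prenyl from C4, giving aromatic 3,5-diprenyl-2,4,6-trihydroxybenzophenone, whose two prenylated ring carbons are symmetry-equivalent.
2. The second cut opens the ring at C1–C6 (Claisen closure, ester carbonyl to ketone CH2) and at C2–C3 (enolate C-acylation). This leaves ethyl benzoylacetate (C1, C2 and the benzoyl group) and a C3–C6 unit.
3. Enabling feature: ring atoms C3(O)–C4(prenyl)–C5(O)–C6(prenyl) are the head-to-tail β-lactone dimer of prenylketene (lactone C=O = C3, ring CH = C4, enol carbon = C5, exocyclic alkylidene carbon = C6). One acid chloride therefore supplies four ring carbons, two oxygens and two prenyl groups in register.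
4. Forward: Johnson–Claisen, saponification, acid chloride, ketene dimer. A formal [4+2] annulation of the dimer with benzoylacetate builds the only ring made in the route, first as the phloroglucinol. C-prenylation then dearomatises it to the target.
5. Stereochemistry: the target has no stereocentre and no stereogenic double bond. The stereocentre and Z-alkene of the racemic dimer are erased in the annulation.

Key step: step 5

Remark on the chemistry: the target is a tautomeric β-triketone. The enol form of the given SMILES is taken as one of several equilibrating tautomers, and the annulation product 12 is written as its aromatic triphenol tautomer.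

**Step 1**
Reactants: 1 2-methylbut-3-en-2-ol; 2 triethyl orthoacetate
Product: 5 ethyl 5-methylhex-4-enoate, via mixed orthoester 3 (not isolated), via ketene acetal 4 (not isolated)
Conditions: EtCO2H (cat.), excess 2 neat, 140 °C, EtOH distilled off
Reagents that add atoms: triethyl orthoacetate (2), CC(OCC)(OCC)OCC
Why: Johnson–Claisen rearrangement, in which acid-catalysed exchange gives the mixed orthoester, loss of ethanol gives the ketene acetal, and its chair [3,3]-sigmatropic shift should deliver the γ,δ-unsaturated ester with the prenyl-type trisubstituted alkene; no stereocentre is formed.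

**Step 2**
Reactants: 5 ethyl 5-methylhex-4-enoate
Product: 6 5-methylhex-4-enoic acid
Conditions: LiOH·H2O, THF/H2O, rt; then 1 M HCl
Reagents that add atoms: lithium hydroxide, [Li+].[OH-]
Why: Ester saponification under mild conditions that should leave the trisubstituted alkene untouched.

**Step 3**
Reactants: 6 5-methylhex-4-enoic acid
Product: 7 5-methylhex-4-enoyl chloride
Conditions: (COCl)2, DMF (cat.), CH2Cl2, 0 °C → rt; concentrate
Reagents that add atoms: oxalyl chloride, O=C(Cl)C(=O)Cl
Why: Acid chloride formation through the Vilsmeier-type chloroiminium catalyst at low temperature, with the gaseous by-products swept out so that the trisubstituted alkene should not be hydrochlorinated.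

**Step 4**
Reactants: 7 5-methylhex-4-enoyl chloride (two molecules)
Product: 9 (Z)-3-(3-methylbut-2-en-1-yl)-4-(4-methylpent-3-en-1-ylidene)oxetan-2-one (racemic), via prenylketene 8 (not isolated)
Conditions: Et3N (1.1 equiv), Et2O, 0 °C → rt; filter, concentrate
Reagents that add atoms: none
Why: Dehydrochlorination of an aliphatic acid chloride by triethylamine gives the aldoketene, which should dimerise head-to-tail by the usual formal [2+2] pathway to the (Z)-4-alkylidene-β-lactone (alkyl ketene dimer synthesis); the ring stereocentre forms racemic, which does not matter because it is erased in step 5.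

**Step 5**
Reactants: 9 (Z)-3-(3-methylbut-2-en-1-yl)-4-(4-methylpent-3-en-1-ylidene)oxetan-2-one; 10 ethyl benzoylacetate (ethyl 3-oxo-3-phenylpropanoate)
Product: 12 phenyl[2,4,6-trihydroxy-3,5-bis(3-methylbut-2-en-1-yl)phenyl]methanone, via open-chain tetracarbonyl ester 11 (not isolated)
Conditions: NaH (1.0 equiv), THF, 0 °C; add 9, 0 °C → rt until 9 is consumed; then LDA (2.6 equiv), −78 °C → rt; cold 1 M HCl work-up
Reagents that add atoms: none
Why: The sodium enolate of 10 should be C-acylated at the strained lactone carbonyl of 9 (acyl–oxygen cleavage), joining C2 to C3 and giving open-chain tetracarbonyl 11; LDA then takes the salt of 11 to its trianion, whose terminal carbanion (the CH2 next to the C5 ketone, formerly the exocyclic alkylidene carbon of 9) attacks the ester carbonyl in a Claisen condensation, and loss of ethoxide followed by enolisation gives the triphenolate of 12. The closest known reaction types are the acetoacetylation of active-methylene enolates by diketene, the terminal acylation of β-diketone dianions by esters, and the base-induced Claisen cyclisation of triketo esters to acylphloroglucinols. The carbocycle closes in a favoured 6-(enolendo)-exo-trig mode at the ester carbonyl. No stereocentre is formed, and the stereocentre and Z-alkene of 9 are erased. The step needs C- over O-cyclisation (which would give a 2-pyrone) and attack at the ester (Claisen) over attack at the benzoyl carbonyl (aldol to a biaryl resorcylate): in the trianion the benzoyl and C3 carbonyls are held as a chelated diketonate so that only the ester keeps carbonyl character, the terminal carbanion is far more nucleophilic than any enolate oxygen, and aromatisation makes the Claisen product irreversible.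

**Step 6**
Reactants: 12 phenyl[2,4,6-trihydroxy-3,5-bis(3-methylbut-2-en-1-yl)phenyl]methanone; 13 prenyl bromide (1-bromo-3-methylbut-2-ene)
Product: 14 2-benzoyl-3,5-dihydroxy-4,4,6-tris(3-methylbut-2-en-1-yl)cyclohexa-2,5-dien-1-one (target)
Conditions: 10% aq. KOH, 0 °C; 13 (1.05 equiv), 0 °C → rt; then 1 M HCl to pH 3
Reagents that add atoms: prenyl bromide (13), CC(C)=CCBr
Why: Dearomatising C-alkylation (SN2 with an allylic bromide) of the acylphloroglucinol polyanion at a ring carbon that already bears a prenyl group, favoured over O-alkylation in water where the phenoxide oxygens are hydrogen-bonded; the two prenylated carbons are symmetry-equivalent, so one constitution should result, and the new quaternary carbon carries two identical groups and is not a stereocentre.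

**Compound list**

1 | 2-methylbut-3-en-2-ol | C=CC(C)(C)O | starting material
2 | triethyl orthoacetate | CC(OCC)(OCC)OCC | starting material
3 | 3-(1,1-diethoxyethoxy)-3-methylbut-1-ene (mixed orthoester) | CC(OCC)(OCC)OC(C)(C)C=C | intermediate
4 | 3-[(1-ethoxyethenyl)oxy]-3-methylbut-1-ene (ketene acetal) | C=C(OCC)OC(C)(C)C=C | intermediate
5 | ethyl 5-methylhex-4-enoate | CCOC(=O)CCC=C(C)C | intermediate
6 | 5-methylhex-4-enoic acid | CC(C)=CCCC(=O)O | intermediate
7 | 5-methylhex-4-enoyl chloride | CC(C)=CCCC(=O)Cl | intermediate
8 | 5-methylhexa-1,4-dien-1-one (prenylketene) | CC(C)=CCC=C=O | intermediate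
9 | (Z)-3-(3-methylbut-2-en-1-yl)-4-(4-methylpent-3-en-1-ylidene)oxetan-2-one, racemic | CC(C)=CC/C=C1\OC(=O)C1CC=C(C)C | intermediate
10 | ethyl benzoylacetate (ethyl 3-oxo-3-phenylpropanoate) | CCOC(=O)CC(=O)c1ccccc1 | starting material
11 | ethyl 2-benzoyl-9-methyl-4-(3-methylbut-2-en-1-yl)-3,5-dioxodec-8-enoate | CCOC(=O)C(C(=O)c1ccccc1)C(=O)C(CC=C(C)C)C(=O)CCC=C(C)C | intermediate
12 | phenyl[2,4,6-trihydroxy-3,5-bis(3-methylbut-2-en-1-yl)phenyl]methanone | CC(C)=CCc1c(O)c(CC=C(C)C)c(O)c(C(=O)c2ccccc2)c1O | intermediate
13 | prenyl bromide (1-bromo-3-methylbut-2-ene) | CC(C)=CCBr | starting material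
14 | 2-benzoyl-3,5-dihydroxy-4,4,6-tris(3-methylbut-2-en-1-yl)cyclohexa-2,5-dien-1-one | CC(C)=CCC1=C(O)C(CC=C(C)C)(CC=C(C)C)C(O)=C(C(=O)c2ccccc2)C1=O | target

**Step count and risks**

Total steps: 6. Longest linear sequence: 6 steps (1 → 5 → 6 → 7 → 9 → 12 → 14).

Most likely to fail, first: step 5. The polyanion may form incompletely, so that the enol oxygen at C5 lactonises onto the ester (2-pyrone formation). The carbanion may add to the benzoyl carbonyl (aldol closure with aromatisation to a biaryl). Retro-Claisen loss of the benzoyl group may also compete. The fallback gives up ring construction for this intermediate and uses known phloroglucinol chemistry. It sets out from prenyl bromide 13 and purchased 2,4,6-trihydroxybenzophenone F1. Twofold C-prenylation in cold aqueous KOH with about two equivalents of 13 should pass through 3-prenyl-2,4,6-trihydroxybenzophenone F2 and come back to the route at 12, at the cost of a separation from under- and over-prenylated material.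

Second: step 6. O-prenylation, a second dearomatising alkylation at the remaining prenylated carbon, and acid-induced chroman formation during work-up can all erode the product. The fallback changes the electrophile and the mechanism to a Tsuji–Trost allylation. It sets out from 12, which is converted to its sodium salt (NaH, THF) and treated with purchased prenyl acetate F3 and Pd(PPh3)4 (cat.). The η3-prenyl palladium complex should be attacked at its unsubstituted terminus to give the linear prenyl group, and any O-prenyl ether re-ionises under Pd(0) and funnels to the C-alkylated product. The fallback comes back to the route at 14.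

Third: step 4. The ketene may oligomerise beyond the dimer, the β-lactone may hydrolyse during isolation, and residual HCl from step 3 may add across the trisubstituted alkenes. The fallback avoids the ketene dimer and assembles the open chain linearly. It sets out from 7 and 10: C-acylation of 10 with 7 under MgCl2/Et3N soft enolisation (MeCN, 0 °C) should give ethyl 2-benzoyl-7-methyl-3-oxooct-6-enoate F4. Its dianion (LDA, THF, −78 °C) is acylated at the terminal CH2 by ester 5 (terminal acylation of a β-diketone dianion by an ester). This comes back to the route at 11, which with further LDA in the same flask closes to 12 as in step 5.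

**Further compounds**

F1 | step 5 | 2,4,6-trihydroxybenzophenone (purchased) | O=C(c1ccccc1)c1c(O)cc(O)cc1O
F2 | step 5 | 3-prenyl-2,4,6-trihydroxybenzophenone | CC(C)=CCc1c(O)cc(O)c(C(=O)c2ccccc2)c1O
F3 | step 6 | prenyl acetate (purchased) | CC(C)=CCOC(C)=O
F4 | step 4 | ethyl 2-benzoyl-7-methyl-3-oxooct-6-enoate | CCOC(=O)C(C(=O)c1ccccc1)C(=O)CCC=C(C)C
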